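The 2H-chromene ring B is disconnected at C4–C4a, leading back to an enantiopure tertiary aryl propargyl ether whose O1–C2 bond is never broken. A monovalent-gold 6-endo-dig hydroarylation forms C4–C4a, closes ring B and installs the C3=C4 alkene in one operation. It exploits C4a as the only free carbon ortho to O1, since C8 carries the methyl group. The precursor is a terminal alkyne with an (S)-configured ether carbon, a pivalate-protected C6 oxygen and an E-enoate chain end. Both stereocentres (C2 and C8', each S) derive from one geraniol-based carbinol; the tail is joined last by Stille coupling.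

Key step: step 9

Remark: L-(+)-diethyl tartrate is taken to give (2S,3S)-2,3-epoxygeraniol; ring locants (O1, C2, C3, C4, C4a, C8, C8a) are those of the 2H-chromene, and primed locants refer to the C2 side chain.

**Step 1**
Reactants: 1 geraniol
Product: 2 [(2S,3S)-3-methyl-3-(4-methylpent-3-en-1-yl)oxiran-2-yl]methanol ((2S,3S)-2,3-epoxygeraniol)
Conditions: Ti(OiPr)4 (5 mol%), L-(+)-diethyl tartrate (7 mol%), t-BuOOH, 4 Å MS, CH2Cl2, −20 °C
Reagents that add atoms: tert-butyl hydroperoxide, CC(C)(C)OO
Why: Sharpless asymmetric epoxidation, in which the titanium–tartrate complex bound to the allylic hydroxyl delivers oxygen to one face of the 2,3-alkene only (the remote 6,7-alkene is not directed), should give the (2S,3S)-epoxide and thereby sets the configuration of the future carbinol carbon.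

**Step 2**
Reactants: 2 (2S,3S)-2,3-epoxygeraniol
Product: 3 (2S,3R)-3-(chloromethyl)-2-methyl-2-(4-methylpent-3-en-1-yl)oxirane
Conditions: PPh3, CCl4, NaHCO3, reflux
Reagents that add atoms: carbon tetrachloride, ClC(Cl)(Cl)Cl
Why: Appel chlorination proceeds through an alkoxyphosphonium chloride and SN2 displacement at the primary carbon under buffered neutral conditions, so the epoxide and both stereocentres are untouched (the ring CH changes descriptor from S to R only because chlorine alters the priorities).

**Step 3**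
Reactants: 3 (2S,3R)-3-(chloromethyl)-2-methyl-2-(4-methylpent-3-en-1-yl)oxirane
Product: 5 (3S)-3,7-dimethyloct-6-en-1-yn-3-ol, via lithium chlorovinyl alkoxide 4 (not isolated)
Conditions: n-BuLi (3.2 equiv), THF, −78 → −30 °C; aq. NH4Cl
Reagents that add atoms: none
Why: Base-induced double elimination of a 2,3-epoxy chloride, in which lithiation at the chloromethyl carbon opens the epoxide by β-elimination at the CH–O bond to give 4 and a second dehydrochlorination gives the alkynide, never breaks the tertiary C–O bond, so the carbinol carbon keeps its configuration (S).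

**Step 4**
Reactants: 6 4-iodo-3-methylphenol
Product: 7 4-iodo-3-methylphenyl pivalate
Conditions: PivCl, Et3N, DMAP (cat.), CH2Cl2, 0 °C → rt
Reagents that add atoms: pivaloyl chloride, CC(C)(C)C(=O)Cl
Why: DMAP-catalysed O-acylation (nucleophilic acyl substitution) masks the phenol as a hindered ester that should tolerate the oxidising, acidic and gold-catalysed steps ahead and is later removed reductively.

**Step 5**
Reactants: 7 4-iodo-3-methylphenyl pivalate; 8 1,3,5-trimethoxybenzene
Product: 10 [2-methyl-4-(pivaloyloxy)phenyl](2,4,6-trimethoxyphenyl)iodonium tosylate, via hydroxy(tosyloxy)iodoarene 9 (not isolated)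
Conditions: mCPBA, TsOH·H2O, MeCN, 77 °C; then 8, 77 °C → rt; Et2O trituration
Reagents that add atoms: 4-methylbenzenesulfonic acid monohydrate, Cc1ccc(S(=O)(=O)O)cc1.O; 3-chloroperbenzoic acid, OOC(=O)c1cccc(Cl)c1 (supplies only the hydroxyl oxygen of 9)
Why: One-pot diaryliodonium salt synthesis, in which peracid oxidation of the aryl iodide in the presence of TsOH gives the trivalent-iodine species 9 and this electrophile substitutes the very electron-rich trimethoxybenzene by electrophilic aromatic substitution with loss of water.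

**Step 6**
Reactants: 5 (3S)-3,7-dimethyloct-6-en-1-yn-3-ol; 10 [2-methyl-4-(pivaloyloxy)phenyl](2,4,6-trimethoxyphenyl)iodonium tosylate
Product: 11 4-{[(3S)-3,7-dimethyloct-6-en-1-yn-3-yl]oxy}-3-methylphenyl pivalate
Conditions: NaH, THF/toluene, 0 °C; then 10, rt
Reagents that add atoms: none
Why: Metal-free O-arylation of a tertiary alkoxide with a diaryliodonium salt (alkoxide exchange at iodine, then ligand coupling) transfers the ortho-methylated, less electron-rich aryl group while the trimethoxyphenyl group leaves as its iodide, and it forms the O–aryl bond without touching the carbinol C–O bond, so the S configuration is retained.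

**Step 7**
Reactants: 11 4-{[(3S)-3,7-dimethyloct-6-en-1-yn-3-yl]oxy}-3-methylphenyl pivalate
Product: 13 3-methyl-4-{[(3S)-3-methyl-6-oxohex-1-yn-3-yl]oxy}phenyl pivalate, via secondary ozonide 12 (not isolated)
Conditions: O3/O2, CH2Cl2, −78 °C (Sudan red 7B end point); then PPh3, −78 °C → rt
Reagents that add atoms: ozone, [O-][O+]=O
Why: Ozonolysis (Criegee mechanism) with reductive work-up cleaves the electron-rich trisubstituted alkene far faster than ozone attacks the terminal alkyne or the acylated arene, and the indicator dye guards against over-oxidation.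

**Step 8**
Reactants: 13 3-methyl-4-{[(3S)-3-methyl-6-oxohex-1-yn-3-yl]oxy}phenyl pivalate; 14 ethyl 2-(triphenylphosphoranylidene)propanoate
Product: 15 ethyl (2E,6S)-2,6-dimethyl-6-[2-methyl-4-(pivaloyloxy)phenoxy]oct-2-en-7-ynoate
Conditions: CH2Cl2, rt → 40 °C
Reagents that add atoms: none
Why: Wittig olefination with a stabilised α-methyl ylide is reliably E-selective with aliphatic aldehydes and mild enough to leave the alkyne, the pivalate and the ether centre alone.

**Step 9**
Reactants: 15 ethyl (2E,6S)-2,6-dimethyl-6-[2-methyl-4-(pivaloyloxy)phenoxy]oct-2-en-7-ynoate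
Product: 16 ethyl (2E)-5-[(2S)-2,8-dimethyl-6-(pivaloyloxy)-2H-chromen-2-yl]-2-methylpent-2-enoate
Conditions: Ph3PAuNTf2 (3 mol%), dry CH2Cl2, rt, dark
Reagents that add atoms: none
Why: The cationic gold centre binds the terminal alkyne of 15, the arene carbon ortho to the ether oxygen (future C4a) attacks the terminal alkyne carbon in a Friedel–Crafts manner, and rearomatisation followed by protodeauration of the vinylgold releases the C3=C4 alkene and the catalyst. The closest known reaction type is the monovalent-gold-catalysed intramolecular hydroarylation of aryl propargyl ethers to 2H-chromenes, which is established for 1,1-disubstituted terminal propargyl ethers. Ring B closes in the 6-endo-dig mode, which the short O–C tether should favour over 5-exo-dig attack at the internal alkyne carbon. No stereocentre is created: the O1–C2 bond and the other three bonds of the carbinol-derived carbon are untouched, so the S configuration passes unchanged from 15 to 16. Regioselectivity on the arene is fixed because C4a is the only unsubstituted carbon ortho to the ether oxygen (the other ortho carbon carries the methyl group), and chemoselectivity over 1,6-enyne cycloisomerisation is secured by the electron-poor enoate, a poor nucleophile toward the gold–alkyne complex.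

**Step 10**
Reactants: 16 ethyl (2E)-5-[(2S)-2,8-dimethyl-6-(pivaloyloxy)-2H-chromen-2-yl]-2-methylpent-2-enoate
Product: 17 (2S)-2-[(3E)-5-hydroxy-4-methylpent-3-en-1-yl]-2,8-dimethyl-2H-chromen-6-ol
Conditions: i-Bu2AlH (5 equiv), CH2Cl2, −78 → 0 °C; aq. KNaC4H4O6
Reagents that add atoms: none
Why: Hydride reduction with diisobutylaluminium hydride reduces the enoate 1,2 to the E-allylic alcohol and cleaves the aryl pivalate to the phenol in the same operation, without affecting the chromene alkene or the ether centre.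

**Step 11**
Reactants: 17 (2S)-2-[(3E)-5-hydroxy-4-methylpent-3-en-1-yl]-2,8-dimethyl-2H-chromen-6-ol
Product: 18 (2S)-2-[(3E)-5-bromo-4-methylpent-3-en-1-yl]-2,8-dimethyl-2H-chromen-6-ol
Conditions: CBr4, PPh3, CH2Cl2, −30 → 0 °C, under argon
Reagents that add atoms: carbon tetrabromide, BrC(Br)(Br)Br
Why: Appel bromination is selective for the allylic alcohol because only its alkoxyphosphonium ion can undergo SN2 displacement by bromide (an aryl–oxygen bond cannot), and the neutral, cold conditions should avoid allylic transposition.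

**Step 12**
Reactants: 5 (3S)-3,7-dimethyloct-6-en-1-yn-3-ol
Product: 19 (1E,3S)-3,7-dimethyl-1-(tributylstannyl)octa-1,6-dien-3-ol
Conditions: Bu3SnH, PdCl2(PPh3)2 (2 mol%), THF, 0 °C → rt
Reagents that add atoms: tributyltin hydride, CCCC[SnH](CCCC)CCCC
Why: Palladium-catalysed hydrostannation adds Sn–H syn across the terminal alkyne and the bulky tertiary carbinol steers tin to the terminal carbon, so the E-vinylstannane should form with the stereocentre untouched.

**Step 13**
Reactants: 18 (2S)-2-[(3E)-5-bromo-4-methylpent-3-en-1-yl]-2,8-dimethyl-2H-chromen-6-ol; 19 (1E,3S)-3,7-dimethyl-1-(tributylstannyl)octa-1,6-dien-3-ol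
Product: 20 (2S)-2-[(3E,6E,8S)-8-hydroxy-4,8,12-trimethyltrideca-3,6,11-trien-1-yl]-2,8-dimethyl-2H-chromen-6-ol (target)
Conditions: Pd2(dba)3 (2.5 mol%), AsPh3 (10 mol%), degassed THF/NMP, 40 °C, dark
Reagents that add atoms: none
Why: Stille coupling of an allylic bromide with an alkenylstannane (oxidative addition to a π-allylpalladium species, transmetalation, reductive elimination at the less hindered CH2 terminus) joins C5' to C6' with retention of both alkene geometries under neutral conditions that tolerate the free phenol and the tertiary alcohol.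

**Compound list**

1 | geraniol, (2E)-3,7-dimethylocta-2,6-dien-1-ol | CC(C)=CCC/C(C)=C/CO | starting material
2 | [(2S,3S)-3-methyl-3-(4-methylpent-3-en-1-yl)oxiran-2-yl]methanol | CC(C)=CCC[C@]1(C)O[C@H]1CO | intermediate
3 | (2S,3R)-3-(chloromethyl)-2-methyl-2-(4-methylpent-3-en-1-yl)oxirane | CC(C)=CCC[C@]1(C)O[C@H]1CCl | intermediate
4 | lithium (3S)-1-chloro-3,7-dimethylocta-1,6-dien-3-olate (alkene geometry undefined) | CC(C)=CCC[C@](C)([O-])C=CCl.[Li+] | intermediate (not isolated)
5 | (3S)-3,7-dimethyloct-6-en-1-yn-3-ol | CC(C)=CCC[C@](C)(O)C#C | intermediate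
6 | 4-iodo-3-methylphenol | Cc1cc(O)ccc1I | starting material
7 | 4-iodo-3-methylphenyl pivalate | Cc1cc(OC(=O)C(C)(C)C)ccc1I | intermediate
8 | 1,3,5-trimethoxybenzene | COc1cc(OC)cc(OC)c1 | starting material
9 | 4-[hydroxy(tosyloxy)-λ3-iodanyl]-3-methylphenyl pivalate | Cc1cc(OC(=O)C(C)(C)C)ccc1I(O)OS(=O)(=O)c1ccc(C)cc1 | intermediate (not isolated)
10 | [2-methyl-4-(pivaloyloxy)phenyl](2,4,6-trimethoxyphenyl)iodonium 4-methylbenzenesulfonate | Cc1cc(OC(=O)C(C)(C)C)ccc1[I+]c1c(OC)cc(OC)cc1OC.Cc1ccc(S(=O)(=O)[O-])cc1 | intermediate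
11 | 4-{[(3S)-3,7-dimethyloct-6-en-1-yn-3-yl]oxy}-3-methylphenyl pivalate | C#C[C@](C)(CCC=C(C)C)Oc1ccc(OC(=O)C(C)(C)C)cc1C | intermediate
12 | 4-{[(3S)-5-(5,5-dimethyl-1,2,4-trioxolan-3-yl)-3-methylpent-1-yn-3-yl]oxy}-3-methylphenyl pivalate (ozonide carbon undefined) | C#C[C@](C)(CCC2OOC(C)(C)O2)Oc1ccc(OC(=O)C(C)(C)C)cc1C | intermediate (not isolated)
13 | 3-methyl-4-{[(3S)-3-methyl-6-oxohex-1-yn-3-yl]oxy}phenyl pivalate | C#C[C@](C)(CCC=O)Oc1ccc(OC(=O)C(C)(C)C)cc1C | intermediate
14 | ethyl 2-(triphenylphosphoranylidene)propanoate | CCOC(=O)C(C)=P(c1ccccc1)(c1ccccc1)c1ccccc1 | starting material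
15 | ethyl (2E,6S)-2,6-dimethyl-6-[2-methyl-4-(pivaloyloxy)phenoxy]oct-2-en-7-ynoate | C#C[C@](C)(CC/C=C(\C)C(=O)OCC)Oc1ccc(OC(=O)C(C)(C)C)cc1C | intermediate
16 | ethyl (2E)-5-[(2S)-2,8-dimethyl-6-(pivaloyloxy)-2H-chromen-2-yl]-2-methylpent-2-enoate | CCOC(=O)/C(C)=C/CC[C@@]1(C)C=Cc2cc(OC(=O)C(C)(C)C)cc(C)c2O1 | intermediate
17 | (2S)-2-[(3E)-5-hydroxy-4-methylpent-3-en-1-yl]-2,8-dimethyl-2H-chromen-6-ol | OC/C(C)=C/CC[C@@]1(C)C=Cc2cc(O)cc(C)c2O1 | intermediate
18 | (2S)-2-[(3E)-5-bromo-4-methylpent-3-en-1-yl]-2,8-dimethyl-2H-chromen-6-ol | BrC/C(C)=C/CC[C@@]1(C)C=Cc2cc(O)cc(C)c2O1 | intermediate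
19 | (1E,3S)-3,7-dimethyl-1-(tributylstannyl)octa-1,6-dien-3-ol | CC(C)=CCC[C@](C)(O)/C=C/[Sn](CCCC)(CCCC)CCCC | intermediate
20 | (2S)-2-[(3E,6E,8S)-8-hydroxy-4,8,12-trimethyltrideca-3,6,11-trien-1-yl]-2,8-dimethyl-2H-chromen-6-ol | CC(C)=CCC[C@](C)(O)/C=C/C/C(C)=C/CC[C@@]1(C)C=Cc2cc(O)cc(C)c2O1 | target

**Step count**

Total: 13 steps. Longest linear sequence: 10 steps (1, 2, 3, 6, 7, 8, 9, 10, 11, 13).

**Steps most likely to fail**

Step 9. The cationic gold catalyst may heterolyse the tertiary propargylic C–O bond (loss of the aryl oxide and elimination to an enyne) faster than the pivalate-bearing ring attacks the alkyne. The terminal alkyne may also be hydrated by adventitious water or drawn off-cycle as a digold acetylide. Fallback: setting out from 15, the thermal aryl propargyl ether cascade (aromatic Claisen rearrangement, 1,5-hydrogen shift, oxa-6π electrocyclisation; N,N-diethylaniline, about 180 °C) should give racemic ethyl (E)-5-[2,8-dimethyl-6-(pivaloyloxy)-2H-chromen-2-yl]-2-methylpent-2-enoate F1. The product is racemic because this pathway opens the O1–C2 bond. Preparative chromatography on a polysaccharide chiral stationary phase would then isolate the S enantiomer and return to the route at 16.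

Step 6. The strongly basic tertiary alkoxide may deprotonate the iodonium salt ortho to iodine and open an aryne pathway that gives regioisomeric ethers. It may instead take the acyl group from the iodonium-activated aryl pivalate, or ligand coupling at the congested oxygen may be sluggish. Fallback: setting out from 5, nucleophilic aromatic substitution of its potassium alkoxide (KN(SiMe3)2, THF/DMF, 0 °C) on 1-fluoro-2-methyl-4-nitrobenzene should give 1-{[(3S)-3,7-dimethyloct-6-en-1-yn-3-yl]oxy}-2-methyl-4-nitrobenzene F2. Reduction with Fe/NH4Cl in aqueous ethanol would give 4-{[(3S)-3,7-dimethyloct-6-en-1-yn-3-yl]oxy}-3-methylaniline F3. Diazotisation (NaNO2, dilute H2SO4, 0 °C) and hydroxylation promoted by Cu2O/Cu(NO3)2 at room temperature would give 4-{[(3S)-3,7-dimethyloct-6-en-1-yn-3-yl]oxy}-3-methylphenol F4. Pivaloylation (PivCl, Et3N, DMAP) then returns to the route at 11.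

Step 13. Regio- and stereochemical integrity may be lost in the π-allylpalladium intermediate (attack at the internal allyl terminus, E/Z equilibration). The free phenol may be O-allylated, or 19 may be protodestannylated. Fallback: setting out from 17, selective acylation of the phenoxide under Schotten–Baumann conditions (PivCl, aq. NaOH, CH2Cl2, Bu4NHSO4) should give (2S)-2-[(3E)-5-hydroxy-4-methylpent-3-en-1-yl]-2,8-dimethyl-2H-chromen-6-yl pivalate F5. Appel bromination (CBr4, PPh3) would give (2S)-2-[(3E)-5-bromo-4-methylpent-3-en-1-yl]-2,8-dimethyl-2H-chromen-6-yl pivalate F6. Copper-mediated allylation of alkyne 5 (CuI, NaI, K2CO3, DMF, rt) would give the skipped enyne (2S)-2-[(3E,8S)-8-hydroxy-4,8,12-trimethyltrideca-3,11-dien-6-yn-1-yl]-2,8-dimethyl-2H-chromen-6-yl pivalate F7. Hydroxyl-directed trans-hydroalumination with NaAlH2(OCH2CH2OCH3)2 in THF would set the E-C6'=C7' alkene and cleave the pivalate in the same operation, returning to the route at 20.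

**Further compounds**

F1 | step 9 | racemic ethyl (E)-5-[2,8-dimethyl-6-(pivaloyloxy)-2H-chromen-2-yl]-2-methylpent-2-enoate | CCOC(=O)/C(C)=C/CCC1(C)C=Cc2cc(OC(=O)C(C)(C)C)cc(C)c2O1
F2 | step 6 | 1-{[(3S)-3,7-dimethyloct-6-en-1-yn-3-yl]oxy}-2-methyl-4-nitrobenzene | C#C[C@](C)(CCC=C(C)C)Oc1ccc([N+](=O)[O-])cc1C
F3 | step 6 | 4-{[(3S)-3,7-dimethyloct-6-en-1-yn-3-yl]oxy}-3-methylaniline | C#C[C@](C)(CCC=C(C)C)Oc1ccc(N)cc1C
F4 | step 6 | 4-{[(3S)-3,7-dimethyloct-6-en-1-yn-3-yl]oxy}-3-methylphenol | C#C[C@](C)(CCC=C(C)C)Oc1ccc(O)cc1C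
F5 | step 13 | (2S)-2-[(3E)-5-hydroxy-4-methylpent-3-en-1-yl]-2,8-dimethyl-2H-chromen-6-yl pivalate | OC/C(C)=C/CC[C@@]1(C)C=Cc2cc(OC(=O)C(C)(C)C)cc(C)c2O1
F6 | step 13 | (2S)-2-[(3E)-5-bromo-4-methylpent-3-en-1-yl]-2,8-dimethyl-2H-chromen-6-yl pivalate | BrC/C(C)=C/CC[C@@]1(C)C=Cc2cc(OC(=O)C(C)(C)C)cc(C)c2O1
F7 | step 13 | (2S)-2-[(3E,8S)-8-hydroxy-4,8,12-trimethyltrideca-3,11-dien-6-yn-1-yl]-2,8-dimethyl-2H-chromen-6-yl pivalate | CC(C)=CCC[C@](C)(O)C#CC/C(C)=C/CC[C@@]1(C)C=Cc2cc(OC(=O)C(C)(C)C)cc(C)c2O1
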